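**Plan**

Numbering used below: C1H3–C2(=O)–C3H2–C4H–C5(=O)–C6(OH)–C7H2–O8–C9Me2–C10H–C11H2–C12H2–C13(Me)–C14H2–C15H; C15 is also bonded to C10 and C6; C16H joins C13 and C4 and carries C17H=C18H–O–acyl.
Retrosynthesis: cut C18–O (copper coupling) and C17=C18 (chromium olefination); C16–C17 and C4–C3 (conjugate addition, enolate alkylation); O8–C7 (epoxide opening) and C6=C7 (methylenation); C13–C16 (radical ring closure); last, C11–C12 and C14–C15 together, a formal [3+3] that opens the cyclohexane into a 2-(methoxycarbonyl)allyl carbonate and dimethyl 3-oxopentanedioate.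
Enabling feature: in the cyclohexane ring C10–C15, C10 carries the only carbon (C9) that can be a carboxyl, so C11 and C15 are the two β-positions of one acrylate (1,3-dielectrophile); C12 and C14 flank C13, which can be a ketone carbon (1,3-dinucleophile) before it becomes the quaternary bridgehead.
Forward ring order: cyclohexane (step 3), then the cycloheptanone bridging C13 and C15 to give the bicyclo[4.3.1]decane (step 11), then the pyran (step 15).
Stereochemistry: C15 from the chiral amine catalyst in step 3; C10 by equilibration to trans; C13 forced by the tether in the ring closure; C16 and C4 by exo-face cuprate addition and anti alkylation; C6 by exo-face epoxidation; E enol ester by E-selective olefination and stereoretentive C–O coupling.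

Key step: step 3

Assumption: hydroquinine or hydroquinidine 1,4-phthalazinediyl diether, (DHQ)2PHAL or (DHQD)2PHAL, is taken by analogy with aryl-substituted carbonates to set C15 of adduct 6; the pseudo-enantiomer that furnishes the (S) centre is the one used.

**Route**

Step 1
Reactants: 1 3-[(tert-butyldimethylsilyl)oxy]propanal; 2 methyl acrylate
Product: 3 methyl 5-[(tert-butyldimethylsilyl)oxy]-3-hydroxy-2-methylidenepentanoate (racemic)
Conditions: DABCO (0.3 equiv), MeOH, rt
Reagents that add atoms: none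
Why: Morita–Baylis–Hillman reaction of an unhindered aliphatic aldehyde with an acrylate; the carbinol centre is racemic and is erased in step 3.

Step 2
Reactants: 3 methyl 5-[(tert-butyldimethylsilyl)oxy]-3-hydroxy-2-methylidenepentanoate
Product: 4 methyl 3-[(tert-butoxycarbonyl)oxy]-5-[(tert-butyldimethylsilyl)oxy]-2-methylidenepentanoate (racemic)
Conditions: Boc2O, DMAP (cat.), CH2Cl2, 0 °C → rt
Reagents that add atoms: di-tert-butyl dicarbonate, CC(C)(C)OC(=O)OC(=O)OC(C)(C)C
Why: DMAP-catalysed O-acylation of the secondary allylic alcohol should give the carbonate that ionises under amine catalysis.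

Step 3
Reactants: 4 methyl 3-[(tert-butoxycarbonyl)oxy]-5-[(tert-butyldimethylsilyl)oxy]-2-methylidenepentanoate; 5 dimethyl 3-oxopentanedioate
Product: 7 trimethyl (4R)-4-{2-[(tert-butyldimethylsilyl)oxy]ethyl}-2-oxocyclohexane-1,3,5-tricarboxylate, via allylation adduct 6 (not isolated)
Conditions: (DHQ)2PHAL or (DHQD)2PHAL (10 mol%, the appropriate pseudo-enantiomer to give 6), 5 (1.5 equiv), toluene, rt, slow addition of 4; then DBU (0.2 equiv), rt
Reagents that add atoms: none
Why: Proposed new method: the tertiary amine adds SN2′ to the acrylate CH2 (C11) of 4 with loss of CO2 and tert-butoxide, which deprotonates 5; the enolate carbon C14 then displaces the chiral ammonium group SN2′ at C15 to give 6 (bond C14–C15), and with DBU the second active methylene C12 adds to the re-formed acrylate terminus C11 (bond C11–C12) to give 7. The closest known reactions are the amine-catalysed asymmetric allylic alkylation of Morita–Baylis–Hillman carbonates with 1,3-dicarbonyl carbon acids and the racemic base-mediated SN2′/Michael [3+3] annulation of the corresponding acetates with 1,3-dinucleophiles; new is their enantioselective merger on an alkyl-substituted carbonate. The cyclohexane closes by a 6-endo-trig Michael addition, both acrylate carbons C10 and C11 ending in the ring. C15 is set by the catalyst, which shields one face of the allylammonium ion in the C–C bond-forming displacement; C10 arises by protonation of the ester enolate and is corrected in step 5; C12 and C14 are epimerisable β-keto ester centres that vanish in step 4. The step needs branched (C15) first attack, secured by the SN2′/SN2′ course on the terminal acrylate CH2; mono-allylation, secured by excess 5 and slow addition of 4; C- rather than O-cyclisation, secured by reversibility of the oxa-Michael path; and no erosion at C15, secured by closing the ring with catalytic base at rt so that the C10 ester enolate cannot re-open the C14–C15 bond.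

Step 4
Reactants: 7 trimethyl (4R)-4-{2-[(tert-butyldimethylsilyl)oxy]ethyl}-2-oxocyclohexane-1,3,5-tricarboxylate
Product: 8 methyl (2S)-2-{2-[(tert-butyldimethylsilyl)oxy]ethyl}-4-oxocyclohexane-1-carboxylate (C1 epimers)
Conditions: LiCl, H2O, DMSO, 140 °C
Reagents that add atoms: none
Why: Krapcho dealkoxycarbonylation should remove only the two β-keto ester groups, leaving the unactivated ester on C10 and the non-enolisable centre C15 untouched.

Step 5
Reactants: 8 methyl (2S)-2-{2-[(tert-butyldimethylsilyl)oxy]ethyl}-4-oxocyclohexane-1-carboxylate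
Product: 9 methyl (1S,2R)-2-{2-[(tert-butyldimethylsilyl)oxy]ethyl}-4-methylidenecyclohexane-1-carboxylate (trans)
Conditions: Ph3PCH3Br, KOt-Bu, THF, 0 °C → rt; then NaOMe, MeOH, 50 °C
Reagents that add atoms: methyltriphenylphosphonium bromide, C[P+](c1ccccc1)(c1ccccc1)c1ccccc1.[Br-]
Why: Wittig methylenation of the ketone, then base equilibration of the ester α-centre C10 to the more stable trans (diequatorial) isomer; with C13 now an alkene no retro-Michael opening can touch C15.

Step 6
Reactants: 9 methyl (1S,2R)-2-{2-[(tert-butyldimethylsilyl)oxy]ethyl}-4-methylidenecyclohexane-1-carboxylate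
Product: 10 2-[(1S,2R)-2-{2-[(tert-butyldimethylsilyl)oxy]ethyl}-4-methylidenecyclohexyl]propan-2-ol
Conditions: MeMgBr (3.5 equiv), THF, 0 °C → rt
Reagents that add atoms: methylmagnesium bromide, C[Mg]Br
Why: Double Grignard addition to the ester should give the tertiary carbinol C9 (future O8 and gem-dimethyl carbon) and fixes C10, which is no longer epimerisable.

Step 7
Reactants: 10 2-[(1S,2R)-2-{2-[(tert-butyldimethylsilyl)oxy]ethyl}-4-methylidenecyclohexyl]propan-2-ol
Product: 11 2-[(1R,2S)-2-(2-hydroxypropan-2-yl)-5-methylidenecyclohexyl]ethan-1-ol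
Conditions: Bu4NF, THF, rt
Reagents that add atoms: none
Why: Fluoride-mediated cleavage of the primary silyl ether.

Step 8
Reactants: 11 2-[(1R,2S)-2-(2-hydroxypropan-2-yl)-5-methylidenecyclohexyl]ethan-1-ol
Product: 12 2-[(1R,2S)-2-(2-hydroxypropan-2-yl)-5-methylidenecyclohexyl]acetaldehyde (in equilibrium with its lactol)
Conditions: (COCl)2, DMSO, CH2Cl2, −78 °C; Et3N
Reagents that add atoms: none
Why: Swern oxidation of the primary alcohol; the tertiary alcohol is inert and the oxidant is spent before the hydroxy aldehyde can close to its lactol, so over-oxidation to a lactone should be avoided.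

Step 9
Reactants: 12 2-[(1R,2S)-2-(2-hydroxypropan-2-yl)-5-methylidenecyclohexyl]acetaldehyde
Product: 13 1-[(1R,2S)-2-(2-hydroxypropan-2-yl)-5-methylidenecyclohexyl]but-3-en-2-ol (carbinol epimers)
Conditions: CH2=CHMgBr (3 equiv), THF, −78 → 0 °C
Reagents that add atoms: vinylmagnesium bromide, C=C[Mg]Br
Why: Grignard addition to the aldehyde (the lactol opens under the basic conditions); the new carbinol centre is removed in step 10.

Step 10
Reactants: 13 1-[(1R,2S)-2-(2-hydroxypropan-2-yl)-5-methylidenecyclohexyl]but-3-en-2-ol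
Product: 14 1-[(1R,2S)-2-(2-hydroxypropan-2-yl)-5-methylidenecyclohexyl]but-3-en-2-one
Conditions: DMP, CH2Cl2, 0 °C → rt
Reagents that add atoms: none
Why: Dess–Martin oxidation of the secondary allylic alcohol to the vinyl ketone; the tertiary alcohol cannot be oxidised.

Step 11
Reactants: 14 1-[(1R,2S)-2-(2-hydroxypropan-2-yl)-5-methylidenecyclohexyl]but-3-en-2-one
Product: 15 (1R,6R,9S)-9-(2-hydroxypropan-2-yl)-6-methylbicyclo[4.3.1]decan-3-one
Conditions: Fe(acac)3 (30 mol%), PhSiH3, EtOH/(CH2OH)2, 60 °C, high dilution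
Reagents that add atoms: none
Why: Hydrogen-atom transfer from an iron hydride to the 1,1-disubstituted alkene gives the tertiary radical at C13 (creating its methyl group), which adds 7-endo-trig to the vinyl ketone terminus C16 (intramolecular Giese reaction); only the face of C13 cis to the C15 side chain can be reached, so the quaternary centre forms with the bridging configuration.

Step 12
Reactants: 15 (1R,6R,9S)-9-(2-hydroxypropan-2-yl)-6-methylbicyclo[4.3.1]decan-3-one
Product: 16 (1R,6S,9S)-9-(2-hydroxypropan-2-yl)-6-methylbicyclo[4.3.1]dec-4-en-3-one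
Conditions: Pd(OCOCF3)2 (5 mol%), DMSO (10 mol%), O2 (1 atm), AcOH, 80 °C
Reagents that add atoms: none
Why: Aerobic palladium-catalysed α,β-dehydrogenation (Saegusa-type, via a divalent palladium enolate and β-hydride elimination); elimination towards C6–C15 would give a strained bridgehead alkene, so the enone should form at C4=C16.

Step 13
Reactants: 16 (1R,6S,9S)-9-(2-hydroxypropan-2-yl)-6-methylbicyclo[4.3.1]dec-4-en-3-one
Product: 18 (1R,4S,5S,6S,9S)-5-ethenyl-9-(2-hydroxypropan-2-yl)-6-methyl-4-(2-methylprop-2-en-1-yl)bicyclo[4.3.1]decan-3-one, via magnesium enolate 17 (not isolated)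
Conditions: CH2=CHMgBr (3.5 equiv), CuI (20 mol%), THF, −40 °C; then 3-iodo-2-methylprop-1-ene, DMPU, −40 → 0 °C
Reagents that add atoms: vinylmagnesium bromide, C=C[Mg]Br; 3-iodo-2-methylprop-1-ene, C=C(C)CI
Why: Copper-catalysed conjugate addition followed by enolate alkylation (three-component coupling); the vinyl group should enter C16 on the exo face of the cycloheptenone, away from the C10–C12 bridge, and the enolate is alkylated at C4 anti to it.

Step 14
Reactants: 18 (1R,4S,5S,6S,9S)-5-ethenyl-9-(2-hydroxypropan-2-yl)-6-methyl-4-(2-methylprop-2-en-1-yl)bicyclo[4.3.1]decan-3-one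
Product: 19 (1S,4S,5S,6S,9S)-5-ethenyl-9-(2-hydroxypropan-2-yl)-6-methyl-2-methylidene-4-(2-methylprop-2-en-1-yl)bicyclo[4.3.1]decan-3-one
Conditions: (CH2O)n, N-methylanilinium trifluoroacetate, THF, reflux
Reagents that add atoms: paraformaldehyde (as formaldehyde), C=O
Why: Mannich-type α-methylenation; of the two α-positions only C6 carries two hydrogens and can eliminate to the enone, while C4 stays in its more stable trans configuration.

Step 15
Reactants: 19 (1S,4S,5S,6S,9S)-5-ethenyl-9-(2-hydroxypropan-2-yl)-6-methyl-2-methylidene-4-(2-methylprop-2-en-1-yl)bicyclo[4.3.1]decan-3-one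
Product: 21 (4S,6R,10S,13S,15S,16S)-tricyclic hydroxy ketone (pyran C6–C7–O8–C9–C10–C15 closed; C6–OH; ethenyl on C16; 2-methylprop-2-enyl on C4), via spiro-epoxy ketone 20 (not isolated)
Conditions: t-BuOOH, DBU, CH2Cl2, 0 °C → rt; then KOt-Bu (0.2 equiv), THF, 0 → 40 °C
Reagents that add atoms: tert-butyl hydroperoxide, CC(C)(C)OO
Why: Weitz–Scheffer epoxidation of the electron-poor exocyclic alkene should place the oxygen on the exo face of C6; the C9 alkoxide then opens the oxirane at its CH2 carbon C7 (6-endo-tet, since SN2 at the quaternary C6 is impossible), closing the pyran and leaving the C6 hydroxyl, with epoxide strain paying for the boat-like cyclohexane.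

Step 16
Reactants: 21 (4S,6R,10S,13S,15S,16S)-tricyclic hydroxy ketone with ethenyl on C16 and 2-methylprop-2-enyl on C4
Product: 22 (4S,6R,10S,13S,15S,16S)-tricyclic keto aldehyde (formyl on C16; 2-oxopropyl on C4)
Conditions: O3, CH2Cl2/MeOH, −78 °C; then Me2S
Reagents that add atoms: ozone, [O-][O+]=O
Why: Ozonolysis with reductive work-up cleaves both terminal alkenes at once, giving the C17 aldehyde and the methyl ketone of the acetonyl group.

Step 17
Reactants: 22 (4S,6R,10S,13S,15S,16S)-tricyclic keto aldehyde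
Product: 24 potassium (E)-alkenyltrifluoroborate (C16–C17H=C18H–BF3K), via alkenyl pinacol boronate 23 (not isolated)
Conditions: CrCl2 (8 equiv), Cl2CHB(pin) (2 equiv), LiI (4 equiv), THF, rt; then KHF2, MeOH/H2O
Reagents that add atoms: 2-(dichloromethyl)-4,4,5,5-tetramethyl-1,3,2-dioxaborolane, ClC(Cl)B1OC(C)(C)C(C)(C)O1; potassium hydrogen difluoride, [K+].[F-].F
Why: Takai–Utimoto olefination with the gem-dichromium reagent from the dichloromethylboronate is selective for the aldehyde over both ketones and should give the E alkenylboronate, which is converted to the trifluoroborate salt.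

Step 18
Reactants: 24 potassium (E)-alkenyltrifluoroborate; 25 3-methylbut-2-enoic acid
Product: 26 CNP0237201.1 (target)
Conditions: CuBr (10 mol%), DMAP (20 mol%), 4 Å MS, O2 (1 atm), MeCN, 60 °C
Reagents that add atoms: none
Why: Copper-catalysed oxidative (Chan–Lam-type) C–O coupling of an alkenyltrifluoroborate with a carboxylic acid proceeds with retention of alkene geometry, so the E enol ester should form; the tertiary alcohol and the ketones take no part.

**Compound list**

1 | 3-[(tert-butyldimethylsilyl)oxy]propanal | O=CCCO[Si](C)(C)C(C)(C)C | starting material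
2 | methyl acrylate | C=CC(=O)OC | starting material
3 | methyl 5-[(tert-butyldimethylsilyl)oxy]-3-hydroxy-2-methylidenepentanoate (racemic) | C=C(C(=O)OC)C(O)CCO[Si](C)(C)C(C)(C)C | intermediate
4 | methyl 3-[(tert-butoxycarbonyl)oxy]-5-[(tert-butyldimethylsilyl)oxy]-2-methylidenepentanoate (racemic) | C=C(C(=O)OC)C(OC(=O)OC(C)(C)C)CCO[Si](C)(C)C(C)(C)C | intermediate
5 | dimethyl 3-oxopentanedioate | COC(=O)CC(=O)CC(=O)OC | starting material
6 | dimethyl 2-[(3S)-5-[(tert-butyldimethylsilyl)oxy]-2-(methoxycarbonyl)pent-1-en-3-yl]-3-oxopentanedioate (C2 epimers) | COC(=O)CC(=O)C(C(=O)OC)[C@H](CCO[Si](C)(C)C(C)(C)C)C(=C)C(=O)OC | intermediate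
7 | trimethyl (4R)-4-{2-[(tert-butyldimethylsilyl)oxy]ethyl}-2-oxocyclohexane-1,3,5-tricarboxylate (epimers at C1, C3, C5 and enol forms) | COC(=O)C1CC(C(=O)OC)C(=O)C(C(=O)OC)[C@@H]1CCO[Si](C)(C)C(C)(C)C | intermediate
8 | methyl (2S)-2-{2-[(tert-butyldimethylsilyl)oxy]ethyl}-4-oxocyclohexane-1-carboxylate (C1 epimers) | COC(=O)C1CCC(=O)C[C@@H]1CCO[Si](C)(C)C(C)(C)C | intermediate
9 | methyl (1S,2R)-2-{2-[(tert-butyldimethylsilyl)oxy]ethyl}-4-methylidenecyclohexane-1-carboxylate (trans) | COC(=O)[C@H]1CCC(=C)C[C@@H]1CCO[Si](C)(C)C(C)(C)C | intermediate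
10 | 2-[(1S,2R)-2-{2-[(tert-butyldimethylsilyl)oxy]ethyl}-4-methylidenecyclohexyl]propan-2-ol | CC(C)(O)[C@H]1CCC(=C)C[C@@H]1CCO[Si](C)(C)C(C)(C)C | intermediate
11 | 2-[(1R,2S)-2-(2-hydroxypropan-2-yl)-5-methylidenecyclohexyl]ethan-1-ol | CC(C)(O)[C@H]1CCC(=C)C[C@@H]1CCO | intermediate
12 | 2-[(1R,2S)-2-(2-hydroxypropan-2-yl)-5-methylidenecyclohexyl]acetaldehyde (open form of the lactol) | CC(C)(O)[C@H]1CCC(=C)C[C@@H]1CC=O | intermediate
13 | 1-[(1R,2S)-2-(2-hydroxypropan-2-yl)-5-methylidenecyclohexyl]but-3-en-2-ol (carbinol epimers) | CC(C)(O)[C@H]1CCC(=C)C[C@@H]1CC(O)C=C | intermediate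
14 | 1-[(1R,2S)-2-(2-hydroxypropan-2-yl)-5-methylidenecyclohexyl]but-3-en-2-one | CC(C)(O)[C@H]1CCC(=C)C[C@@H]1CC(=O)C=C | intermediate
15 | (1R,6R,9S)-9-(2-hydroxypropan-2-yl)-6-methylbicyclo[4.3.1]decan-3-one | CC(C)(O)[C@H]1CC[C@@]2(C)C[C@@H]1CC(=O)CC2 | intermediate
16 | (1R,6S,9S)-9-(2-hydroxypropan-2-yl)-6-methylbicyclo[4.3.1]dec-4-en-3-one | CC(C)(O)[C@H]1CC[C@@]2(C)C[C@@H]1CC(=O)C=C2 | intermediate
17 | bromomagnesium C5 enolate (and C9 bromomagnesium alkoxide) of the C16-ethenyl conjugate adduct of 16 | CC(C)(O[Mg]Br)[C@H]1CC[C@@]2(C)C[C@@H]1CC(O[Mg]Br)=C[C@@H]2C=C | intermediate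
18 | (1R,4S,5S,6S,9S)-5-ethenyl-9-(2-hydroxypropan-2-yl)-6-methyl-4-(2-methylprop-2-en-1-yl)bicyclo[4.3.1]decan-3-one | CC(C)(O)[C@H]1CC[C@@]2(C)C[C@@H]1CC(=O)[C@@H](CC(C)=C)[C@@H]2C=C | intermediate
19 | (1S,4S,5S,6S,9S)-5-ethenyl-9-(2-hydroxypropan-2-yl)-6-methyl-2-methylidene-4-(2-methylprop-2-en-1-yl)bicyclo[4.3.1]decan-3-one | CC(C)(O)[C@H]1CC[C@@]2(C)C[C@@H]1C(=C)C(=O)[C@@H](CC(C)=C)[C@@H]2C=C | intermediate
20 | (4S,6R,10S,13S,15S,16S)-spiro-epoxy ketone: 19 with an oxirane across C6–C7, oxygen on the face of C6 opposite to C10 | CC(C)(O)[C@H]1CC[C@@]2(C)C[C@@H]1[C@@]3(CO3)C(=O)[C@@H](CC(C)=C)[C@@H]2C=C | intermediate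
21 | (4S,6R,10S,13S,15S,16S)-tricyclic hydroxy ketone: pyran (C6–C7–O8–C9–C10–C15) fused to the bicyclo[4.3.1]decan-5-one, C6–OH, C9 gem-dimethyl, C13 methyl, C16 ethenyl, C4 2-methylprop-2-enyl | C=C(C)C[C@@H]1C(=O)[C@]2(O)COC(C)(C)[C@H]3CC[C@@](C)(C[C@@H]32)[C@H]1C=C | intermediate
22 | (4S,6R,10S,13S,15S,16S)-tricyclic keto aldehyde: as 21 with formyl on C16 and 2-oxopropyl on C4 | CC(=O)C[C@@H]1C(=O)[C@]2(O)COC(C)(C)[C@H]3CC[C@@](C)(C[C@@H]32)[C@H]1C=O | intermediate
23 | (E)-alkenyl pinacol boronate: as 22 with C16–C17H=C18H–B(pin) | CC(=O)C[C@@H]1C(=O)[C@]2(O)COC(C)(C)[C@H]3CC[C@@](C)(C[C@@H]32)[C@H]1/C=C/B4OC(C)(C)C(C)(C)O4 | intermediate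
24 | potassium (E)-alkenyltrifluoroborate: as 22 with C16–C17H=C18H–BF3K | CC(=O)C[C@@H]1C(=O)[C@]2(O)COC(C)(C)[C@H]3CC[C@@](C)(C[C@@H]32)[C@H]1/C=C/[B-](F)(F)F.[K+] | intermediate
25 | 3-methylbut-2-enoic acid | CC(C)=CC(=O)O | starting material
26 | CNP0237201.1, (4S,6R,10S,13S,15S,16S), (E)-enol 3-methylbut-2-enoate | CC(=O)C[C@@H]1C(=O)[C@]2(O)COC(C)(C)[C@H]3CC[C@@](C)(C[C@@H]32)[C@H]1/C=C/OC(=O)C=C(C)C | target

**Step count and risks**

Total step count: 18. Longest linear sequence: 18 steps (from 1; 2, 5 and 25 are purchased).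

Steps most likely to fail:

1. Step 3. The alkyl-substituted allylammonium ion may form slowly and be attacked with poor face discrimination, or adduct 6 may be allylated a second time before it cyclises. The fallback sets out from 1 and comes back at 10, forming the same two ring bonds by iminium catalysis. Wittig reaction of 1 with (triphenylphosphoranylidene)acetaldehyde gives (E)-5-[(tert-butyldimethylsilyl)oxy]pent-2-enal F1. Michael addition of 5 (bond C14–C15) and intramolecular Knoevenagel condensation (bond C11–C12) under (S)-α,α-diphenylprolinol trimethylsilyl ether and benzoic acid in toluene give dimethyl (6S)-6-{2-[(tert-butyldimethylsilyl)oxy]ethyl}-2-oxocyclohex-3-ene-1,3-dicarboxylate F2; the shielding model of this catalyst predicts the required C15 configuration. Krapcho dealkoxycarbonylation gives (5S)-5-{2-[(tert-butyldimethylsilyl)oxy]ethyl}cyclohex-2-en-1-one F3. Equilibrating silylation (TMSCl, NaI, Et3N, MeCN) gives tert-butyldimethyl{2-[(1S)-5-[(trimethylsilyl)oxy]cyclohexa-2,4-dien-1-yl]ethoxy}silane F4. Vinylogous Mukaiyama aldol addition to acetone (TiCl4, CH2Cl2, −78 °C) at C10, anti to the C15 substituent, gives (4R,5S)-5-{2-[(tert-butyldimethylsilyl)oxy]ethyl}-4-(2-hydroxypropan-2-yl)cyclohex-2-en-1-one F5. Hydrogenation (H2, Pd/C) gives (3S,4S)-3-{2-[(tert-butyldimethylsilyl)oxy]ethyl}-4-(2-hydroxypropan-2-yl)cyclohexan-1-one F6, and Wittig methylenation returns to 10.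

2. Step 11. The tertiary radical may be reduced by a second hydrogen-atom transfer, or the alkene isomerised, faster than the 7-endo closure, because closure needs the conformer in which both ring substituents are axial. The fallback sets out from 14 and comes back at 15, separating radical generation from ring closure. Cobalt-catalysed Markovnikov hydrochlorination (Co(BF4)2·6H2O with a salicylaldimine ligand, TsCl, PhSiH3, t-BuOOH, EtOH) gives 1-[(1S,2S)-5-chloro-2-(2-hydroxypropan-2-yl)-5-methylcyclohexyl]but-3-en-2-one F7. A tin hydride chain reaction (Bu3SnH by syringe pump, AIBN, toluene, 110 °C) then regenerates the C13 radical at a low, controlled hydrogen-donor concentration and a higher temperature, so that the Giese cyclisation to 15 can compete.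

3. Step 17. Addition of the bulky gem-dichromium reagent to the α-branched, neopentyl-like aldehyde may be slow, with loss of E selectivity or epimerisation at C16. The fallback sets out from 22 and comes back at 23. Seyferth–Gilbert homologation with dimethyl (1-diazo-2-oxopropyl)phosphonate (K2CO3, MeOH) gives the (4S,6R,10S,13S,15S,16S)-tricyclic keto alkyne with ethynyl on C16 F8. Zirconium-catalysed syn hydroboration (pinacolborane, Cp2Zr(H)Cl, Et3N) fixes the E geometry mechanistically and gives 23, which is carried on with KHF2 as in step 17.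

Further compounds
F1 | step 3 | (E)-5-[(tert-butyldimethylsilyl)oxy]pent-2-enal | O=C/C=C/CCO[Si](C)(C)C(C)(C)C
F2 | step 3 | dimethyl (6S)-6-{2-[(tert-butyldimethylsilyl)oxy]ethyl}-2-oxocyclohex-3-ene-1,3-dicarboxylate (C1 epimers and enol form) | COC(=O)C1=CC[C@@H](CCO[Si](C)(C)C(C)(C)C)C(C(=O)OC)C1=O
F3 | step 3 | (5S)-5-{2-[(tert-butyldimethylsilyl)oxy]ethyl}cyclohex-2-en-1-one | O=C1C=CC[C@@H](CCO[Si](C)(C)C(C)(C)C)C1
F4 | step 3 | tert-butyldimethyl{2-[(1S)-5-[(trimethylsilyl)oxy]cyclohexa-2,4-dien-1-yl]ethoxy}silane | C[Si](C)(C)OC1=CC=C[C@@H](CCO[Si](C)(C)C(C)(C)C)C1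
F5 | step 3 | (4R,5S)-5-{2-[(tert-butyldimethylsilyl)oxy]ethyl}-4-(2-hydroxypropan-2-yl)cyclohex-2-en-1-one | O=C1C=C[C@H](C(C)(C)O)[C@@H](CCO[Si](C)(C)C(C)(C)C)C1
F6 | step 3 | (3S,4S)-3-{2-[(tert-butyldimethylsilyl)oxy]ethyl}-4-(2-hydroxypropan-2-yl)cyclohexan-1-one | O=C1CC[C@H](C(C)(C)O)[C@@H](CCO[Si](C)(C)C(C)(C)C)C1
F7 | step 11 | 1-[(1S,2S)-5-chloro-2-(2-hydroxypropan-2-yl)-5-methylcyclohexyl]but-3-en-2-one (C5 epimers) | CC(C)(O)[C@H]1CCC(C)(Cl)C[C@@H]1CC(=O)C=C
F8 | step 17 | (4S,6R,10S,13S,15S,16S)-tricyclic keto alkyne: as 22 with ethynyl on C16 in place of formyl | CC(=O)C[C@@H]1C(=O)[C@]2(O)COC(C)(C)[C@H]3CC[C@@](C)(C[C@@H]32)[C@H]1C#C
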